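**Retrosynthetic overview**
- Target ⇐ its 5,7-di-O-benzyl ether (hydrogenolysis last). Rings A and B come intact from the starting materials; only ring C is built, and it is the last ring formed.
- Ring C ⇐ O1–C2 hemiketalisation and dehydration of a 2-hydroxy-1,3-diaryl-1,3-dione. Its single free ortho-phenol lies next to the methoxy group, which fixes 8-OMe over 6-OMe.
- Key C2–C3 bond ⇐ carbene-catalysed cross-benzoin. The formyl carbon of 3-hydroxy-4,5-dimethoxybenzaldehyde reacts as an acyl anion (Breslow intermediate) with the formyl carbon of a ring-A aryl glyoxal, joining two natively electrophilic carbons.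
- Aryl glyoxal ⇐ methyl ketone (Riley oxidation) ⇐ 3-iodo ketone (copper-catalysed methoxylation) ⇐ ortho-iodination of di-O-benzyl phloroacetophenone ⇐ phloroacetophenone.

Assumption: the target is an achiral flavonol with no stereocentre, so no enantiocontrol is needed; the sp3 centres in transient intermediates are racemic and are erased.

**Step 1**
Reactants: 1 1-(2,4,6-trihydroxyphenyl)ethanone (2',4',6'-trihydroxyacetophenone)
Product: 2 1-[2,4-bis(benzyloxy)-6-hydroxyphenyl]ethanone
Conditions: BnBr (2.1 equiv), K2CO3 (2.2 equiv), DMF, 0 °C to rt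
Reagents that add atoms: benzyl bromide, BrCc1ccccc1
Why: Williamson ether synthesis in which the para-hydroxyl and one of the two equivalent ortho-hydroxyls are benzylated while the last ortho-hydroxyl is held back by its chelating hydrogen bond to the acetyl group, so a single dibenzyl ether results.

**Step 2**
Reactants: 2 1-[2,4-bis(benzyloxy)-6-hydroxyphenyl]ethanone
Product: 3 1-[4,6-bis(benzyloxy)-2-hydroxy-3-iodophenyl]ethanone
Conditions: benzyltrimethylammonium dichloroiodate (1.05 equiv), NaHCO3 (2 equiv), CH2Cl2/MeOH (5:2), rt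
Reagents that add atoms: benzyltrimethylammonium dichloroiodate, C[N+](C)(C)Cc1ccccc1.Cl[I-]Cl
Why: Electrophilic aromatic iodination directed ortho to the free phenol: C-3 (between OH and OBn) is attacked in preference to C-5, which is wedged between two benzyloxy groups, and the bicarbonate buffer protects the benzyl ethers from HCl.

**Step 3**
Reactants: 3 1-[4,6-bis(benzyloxy)-2-hydroxy-3-iodophenyl]ethanone
Product: 4 1-[4,6-bis(benzyloxy)-2-hydroxy-3-methoxyphenyl]ethanone
Conditions: NaOMe (5 equiv), CuCl (20 mol%), DMF/MeOH (4:1), 110 °C, Ar; then 1 M HCl work-up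
Reagents that add atoms: sodium methoxide, [Na+].[O-]C
Why: Ullmann-type copper-catalysed methoxylation of an ortho-iodophenoxide (the reaction type that turns 5-iodovanillin into syringaldehyde), which puts the methoxy group exactly where iodine was and leaves the benzyl ethers, the ketone and the phenol untouched.

**Step 4**
Reactants: 4 1-[4,6-bis(benzyloxy)-2-hydroxy-3-methoxyphenyl]ethanone
Product: 5 2-[4,6-bis(benzyloxy)-2-hydroxy-3-methoxyphenyl]-2-oxoacetaldehyde
Conditions: SeO2 (1.5 equiv), 1,4-dioxane/H2O (20:1), 95 °C; filter through Celite, dry by toluene azeotrope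
Reagents that add atoms: selenium dioxide, O=[Se]=O
Why: Riley oxidation of the aryl methyl ketone through its enol (ene reaction, then [2,3]-sigmatropic shift and loss of elemental selenium and water) gives the aryl glyoxal; there is no other enolisable or allylic C–H, and the benzyl ethers and the chelated phenol tolerate SeO2.

**Step 5**
Reactants: 5 2-[4,6-bis(benzyloxy)-2-hydroxy-3-methoxyphenyl]-2-oxoacetaldehyde and 6 3-hydroxy-4,5-dimethoxybenzaldehyde (1.5 equiv)
Product: 10 5,7-bis(benzyloxy)-3-hydroxy-2-(3-hydroxy-4,5-dimethoxyphenyl)-8-methoxy-4H-chromen-4-one, via Breslow intermediate 7 (not isolated), via hydroxy diketone 8 (not isolated), via cyclic hemiketal 9 (not isolated)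
Conditions: 2-(pentafluorophenyl)-6,7-dihydro-5H-pyrrolo[2,1-c][1,2,4]triazol-2-ium tetrafluoroborate (15 mol%), i-Pr2NEt (20 mol%), 4 Å MS, THF, rt, Ar, 5 added over 4 h; then TsOH·H2O (40 mol%), 50 °C
Reagents that add atoms: none
Why: Proposed new method: a chemoselective carbene-catalysed cross-benzoin run as a cascade — the triazolylidene converts the ordinary aldehyde 6 (held in excess as the catalyst resting state) into Breslow intermediate 7, an acyl anion equivalent that attacks the far more electrophilic formyl carbon of glyoxal 5 (fed slowly so that its self-coupling and internal redox are starved; its chelated, electron-rich ketone carbon does not compete), giving 8, whose only free ortho-phenol adds to the new aryl ketone to give hemiketal 9, and acid-assisted loss of water to the aromatic pyranone 10 pulls the reversible benzoin equilibrium forward (a reversed pairing would give only an enediol tautomer of 8 that funnels to the same 10); the closest known reaction types are triazolium-carbene cross-benzoin additions of aromatic aldehydes to activated carbonyl acceptors and the acid cyclodehydration of 2-hydroxy-1,3-diaryl-1,3-diones to flavonols; water is the only by-product and the racemic sp3 centres of 8 and 9 are erased.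

**Step 6**
Reactants: 10 5,7-bis(benzyloxy)-3-hydroxy-2-(3-hydroxy-4,5-dimethoxyphenyl)-8-methoxy-4H-chromen-4-one
Product: 11 3,5,7-trihydroxy-2-(3-hydroxy-4,5-dimethoxyphenyl)-8-methoxy-4H-chromen-4-one (CNP0225742.0)
Conditions: H2 (1 atm), Pd/C (10 wt%), THF/MeOH (1:1), rt
Reagents that add atoms: none
Why: Catalytic hydrogenolysis cleaves both benzyl ethers as toluene, while the tetrasubstituted C2=C3 bond of the vinylogous ester, the aryl methyl ethers and the phenols are inert under these conditions; the product is achiral.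

**Compound list**
1 | 1-(2,4,6-trihydroxyphenyl)ethanone | CC(=O)c1c(O)cc(O)cc1O | starting material
2 | 1-[2,4-bis(benzyloxy)-6-hydroxyphenyl]ethanone | CC(=O)c1c(O)cc(OCc2ccccc2)cc1OCc1ccccc1 | intermediate
3 | 1-[4,6-bis(benzyloxy)-2-hydroxy-3-iodophenyl]ethanone | CC(=O)c1c(O)c(I)c(OCc2ccccc2)cc1OCc1ccccc1 | intermediate
4 | 1-[4,6-bis(benzyloxy)-2-hydroxy-3-methoxyphenyl]ethanone | COc1c(O)c(C(C)=O)c(OCc2ccccc2)cc1OCc1ccccc1 | intermediate
5 | 2-[4,6-bis(benzyloxy)-2-hydroxy-3-methoxyphenyl]-2-oxoacetaldehyde | COc1c(O)c(C(=O)C=O)c(OCc2ccccc2)cc1OCc1ccccc1 | intermediate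
6 | 3-hydroxy-4,5-dimethoxybenzaldehyde | COc1cc(C=O)cc(O)c1OC | starting material
7 | Breslow intermediate, the carbene-bound enaminol of 6: 5-{hydroxy[2-(pentafluorophenyl)-6,7-dihydro-2H-pyrrolo[2,1-c][1,2,4]triazol-3(5H)-ylidene]methyl}-2,3-dimethoxyphenol (alkene geometry not defined) | COc1cc(C(O)=C2N(c3c(F)c(F)c(F)c(F)c3F)N=C3CCCN23)cc(O)c1OC | intermediate
8 | 1-[4,6-bis(benzyloxy)-2-hydroxy-3-methoxyphenyl]-2-hydroxy-3-(3-hydroxy-4,5-dimethoxyphenyl)propane-1,3-dione (racemic) | COc1c(O)c(C(=O)C(O)C(=O)c2cc(O)c(OC)c(OC)c2)c(OCc2ccccc2)cc1OCc1ccccc1 | intermediate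
9 | 5,7-bis(benzyloxy)-2,3-dihydroxy-2-(3-hydroxy-4,5-dimethoxyphenyl)-8-methoxychroman-4-one (racemic mixture of diastereomers) | COc1c(OCc2ccccc2)cc(OCc2ccccc2)c2c1OC(O)(c1cc(O)c(OC)c(OC)c1)C(O)C2=O | intermediate
10 | 5,7-bis(benzyloxy)-3-hydroxy-2-(3-hydroxy-4,5-dimethoxyphenyl)-8-methoxy-4H-chromen-4-one | COc1c(OCc2ccccc2)cc(OCc2ccccc2)c2c(=O)c(O)c(-c3cc(O)c(OC)c(OC)c3)oc12 | intermediate
11 | 3,5,7-trihydroxy-2-(3-hydroxy-4,5-dimethoxyphenyl)-8-methoxy-4H-chromen-4-one | COc1cc(-c2oc3c(OC)c(O)cc(O)c3c(=O)c2O)cc(O)c1OC | target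

**Totals and risks**
Total step count: 6. Longest linear sequence: 6 steps (1 → 2 → 3 → 4 → 5 → 10 → 11); aldehyde 6 enters unprotected in step 5.

Most likely to fail, in order:

Step 5 (carbene cross-benzoin cascade). The carbene may be drained by glyoxal 5 itself (self-coupling, internal redox to a mandelate-type lactone) or by hydride transfer, so that little of 8 forms. The fallback keeps the same C2–C3 bond but uses a stoichiometric, pre-formed acyl anion; it sets out from 6 (with 5) and comes back to the route at 10. Aldehyde 6 is converted with propane-1,3-dithiol and BF3·OEt2 (CH2Cl2, 0 °C) into 2-(3-hydroxy-4,5-dimethoxyphenyl)-1,3-dithiane F1. Its dilithio derivative (n-BuLi, 2.2 equiv, THF, −78 to −20 °C) is added to the lithium phenoxide of 5 (LiHMDS, 1 equiv, −78 °C) and attacks the formyl carbon, giving the dithiane-masked adduct 1-[4,6-bis(benzyloxy)-2-hydroxy-3-methoxyphenyl]-2-hydroxy-2-[2-(3-hydroxy-4,5-dimethoxyphenyl)-1,3-dithian-2-yl]ethanone F2. MeI/CaCO3 in aqueous MeCN (45 °C) removes the dithiane to release hydroxy diketone 8, which closes and dehydrates (TsOH·H2O, 50 °C) to 10.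

Step 3 (copper-catalysed methoxylation). The iodide is flanked on both sides and may be reduced back to 2 or couple slowly. The fallback replaces direct C–O coupling by boron oxidation and O-methylation; it sets out from 3 and comes back at 4. Miyaura borylation (B2pin2, PdCl2(dppf), KOAc, dioxane, 90 °C) gives 1-[4,6-bis(benzyloxy)-2-hydroxy-3-(4,4,5,5-tetramethyl-1,3,2-dioxaborolan-2-yl)phenyl]ethanone F3. Oxidation (NaBO3·4H2O, THF/H2O, rt) gives 1-[4,6-bis(benzyloxy)-2,3-dihydroxyphenyl]ethanone F4. MeI (1.05 equiv)/K2CO3 in acetone then methylates only the non-chelated 3-hydroxyl, giving 4.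

Step 4 (Riley oxidation). Over-oxidation to the arylglyoxylic acid, selenium residues, or oligomerisation of the electron-rich ortho-hydroxy glyoxal may spoil the material for step 5. The fallback is selenium-free and goes through a halide; it sets out from 4 and comes back at 5. CuBr2 (2 equiv, EtOAc/CHCl3, reflux) brominates the methyl group to give 1-[4,6-bis(benzyloxy)-2-hydroxy-3-methoxyphenyl]-2-bromoethanone F5. Base-free Kornblum oxidation in DMSO at rt then gives 5; leaving out base keeps the phenol from closing onto the bromide to a coumaranone.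

**Further compounds**
F1 | step 5 | 2-(3-hydroxy-4,5-dimethoxyphenyl)-1,3-dithiane | COc1cc(C2SCCCS2)cc(O)c1OC
F2 | step 5 | 1-[4,6-bis(benzyloxy)-2-hydroxy-3-methoxyphenyl]-2-hydroxy-2-[2-(3-hydroxy-4,5-dimethoxyphenyl)-1,3-dithian-2-yl]ethanone (racemic) | COc1c(O)c(C(=O)C(O)C2(c3cc(O)c(OC)c(OC)c3)SCCCS2)c(OCc2ccccc2)cc1OCc1ccccc1
F3 | step 3 | 1-[4,6-bis(benzyloxy)-2-hydroxy-3-(4,4,5,5-tetramethyl-1,3,2-dioxaborolan-2-yl)phenyl]ethanone | CC(=O)c1c(O)c(B2OC(C)(C)C(C)(C)O2)c(OCc2ccccc2)cc1OCc1ccccc1
F4 | step 3 | 1-[4,6-bis(benzyloxy)-2,3-dihydroxyphenyl]ethanone | CC(=O)c1c(O)c(O)c(OCc2ccccc2)cc1OCc1ccccc1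
F5 | step 4 | 1-[4,6-bis(benzyloxy)-2-hydroxy-3-methoxyphenyl]-2-bromoethanone | COc1c(O)c(C(=O)CBr)c(OCc2ccccc2)cc1OCc1ccccc1
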